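**Retrosynthetic overview**
1. Target 23 ⇐ hepta-O-benzyl diolide 22 by one global hydrogenolysis.
2. 22 ⇐ one-flask head-to-tail union of two mellein-type isochromanone lactones: 10 opened to an alkoxide/carboxylate (unit A) and 14 opened and armed as acyl chloride/2'-mesylate (unit B). O-acylation (retention) then carboxylate SN2 (inversion, gives 2'R of unit B) closes the 12-membered ring last.
3. 14 ⇐ 10 by para-oxygenation of the chelated C-8 phenol via the quinone (ring B = hydroxylated ring A), so both halves come from one lactone.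
4. 10 ⇐ aryl bromide 7 (Br/Li exchange, CO2, lactonisation; the six-membered lactone ring is formed first) ⇐ anti benzyloxy alcohol 6 ⇐ (S,S)-epoxide 5 ⇐ (E)-propenylarene 4.
5. 4 ⇐ 3,4,5-trihydroxybenzaldehyde 1 (selective 4-O-methylation, benzylation, Julia–Kocienski olefination).

Assumption: the diolide is taken to arise in nature by head-to-tail double esterification of two 4-hydroxymellein-type units, ring B being the C-5 (para) hydroxylated form of ring A; C-1' = benzylic carbinol carbon, C-2' = methyl carbinol carbon, unit A/unit B = the half carrying ring A (one aryl H)/ring B (fully substituted); the ent-Shi ketone is bought as a catalyst.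

**Route**

Step 1
Reactants: 1 3,4,5-trihydroxybenzaldehyde
Product: 2 3,5-dihydroxy-4-methoxybenzaldehyde
Conditions: MeI (1.05 equiv), Li2CO3 (1.2 equiv), DMF, 40 °C, Ar
Reagents that add atoms: iodomethane (CI)
Why: The 4-OH para to the formyl group is by far the most acidic phenol, so a weak base forms only that phenoxide and Williamson O-methylation occurs there selectively.

Step 2
Reactants: 2 3,5-dihydroxy-4-methoxybenzaldehyde
Product: 3 3,5-bis(benzyloxy)-4-methoxybenzaldehyde
Conditions: BnBr (2.3 equiv), K2CO3, DMF, 50 °C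
Reagents that add atoms: benzyl bromide (BrCc1ccccc1)
Why: Williamson benzylation of the two remaining phenols, benzyl being chosen so that every protecting group falls in the last hydrogenolysis.

Step 3
Reactants: 3 3,5-bis(benzyloxy)-4-methoxybenzaldehyde
Product: 4 1,3-bis(benzyloxy)-2-methoxy-5-[(1E)-prop-1-en-1-yl]benzene
Conditions: 5-(ethanesulfonyl)-1-phenyl-1H-tetrazole, KN(SiMe3)2, DME, −60 °C → rt; then 0.5 M HCl wash
Reagents that add atoms: 5-(ethanesulfonyl)-1-phenyl-1H-tetrazole (CCS(=O)(=O)c1nnnn1-c1ccccc1)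
Why: Julia–Kocienski olefination of an aromatic aldehyde with a 1-phenyltetrazolyl sulfone under KN(SiMe3)2/DME gives the (E)-propenylarene with high E selectivity via Smiles rearrangement and anti elimination.

Step 4
Reactants: 4 1,3-bis(benzyloxy)-2-methoxy-5-[(1E)-prop-1-en-1-yl]benzene
Product: 5 (2S,3S)-2-[3,5-bis(benzyloxy)-4-methoxyphenyl]-3-methyloxirane
Conditions: ent-Shi ketone (L-fructose-derived 1,2:4,5-di-O-isopropylidene-β-L-erythro-2,3-hexodiulo-2,6-pyranose, 30 mol%), Oxone (2KHSO5·KHSO4·K2SO4), K2CO3, Bu4NHSO4, MeCN/dimethoxymethane–aq. Na2B4O7 buffer, 0 °C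
Reagents that add atoms: potassium peroxymonosulfate (OOS(=O)(=O)[O-].[K+])
Why: Shi asymmetric epoxidation of a trans-β-methylstyrene-type alkene through the spiro dioxirane transition state gives the (S,S)-epoxide with the L-fructose-derived ketone (the D-fructose ketone gives R,R), which sets C-2' (S) directly and prepares C-1' for inversion.

Step 5
Reactants: 5 (2S,3S)-2-[3,5-bis(benzyloxy)-4-methoxyphenyl]-3-methyloxirane
Product: 6 (1R,2S)-1-(benzyloxy)-1-[3,5-bis(benzyloxy)-4-methoxyphenyl]propan-2-ol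
Conditions: BnOH (5 equiv), BF3·OEt2 (10 mol%), CH2Cl2, −40 °C
Reagents that add atoms: benzyl alcohol (OCc1ccccc1)
Why: Lewis-acid-catalysed epoxide alcoholysis occurs at the benzylic carbon in a borderline SN2 manner with inversion (the 4-methoxy group is twisted out of conjugation by its two ortho neighbours, which limits SN1 scrambling), so C-1' becomes R with its oxygen already benzylated and O-2' left free.

Step 6
Reactants: 6 (1R,2S)-1-(benzyloxy)-1-[3,5-bis(benzyloxy)-4-methoxyphenyl]propan-2-ol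
Product: 7 (1R,2S)-1-(benzyloxy)-1-[3,5-bis(benzyloxy)-2-bromo-4-methoxyphenyl]propan-2-ol
Conditions: NBS (1.05 equiv), MeCN, 0 °C, dark
Reagents that add atoms: N-bromosuccinimide (O=C1CCC(=O)N1Br)
Why: Electrophilic aromatic bromination at the only kind of free ring position, ortho and para to the two benzyloxy groups; the two positions are equivalent, so one regioisomer forms.

Step 7
Reactants: 7 (1R,2S)-1-(benzyloxy)-1-[3,5-bis(benzyloxy)-2-bromo-4-methoxyphenyl]propan-2-ol
Product: 10 (3S,4R)-4,6,8-tris(benzyloxy)-7-methoxy-3-methyl-3,4-dihydro-1H-isochromen-1-one, via aryllithium alkoxide 8 (not isolated), via hydroxy acid 9 (not isolated)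
Conditions: n-BuLi (1.05 equiv) then t-BuLi (2.1 equiv), THF, −78 °C; CO2; 1 M HCl; TsOH·H2O (cat.), PhMe, 40 °C
Reagents that add atoms: carbon dioxide (O=C=O)
Why: Bromine–lithium exchange at −78 °C outruns metalation of the benzyl ethers, carboxylation gives the seco acid, and lactonisation can only give the six-membered isochromanone (the mellein-type ring) because O-1' is blocked, so no phthalide forms and both stereocentres are untouched.

Step 8
Reactants: 10 (3S,4R)-4,6,8-tris(benzyloxy)-7-methoxy-3-methyl-3,4-dihydro-1H-isochromen-1-one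
Product: 11 (3S,4R)-4,6-bis(benzyloxy)-8-hydroxy-7-methoxy-3-methyl-3,4-dihydro-1H-isochromen-1-one
Conditions: MgBr2·OEt2 (3 equiv), PhMe/Et2O, 70 °C; dilute HCl work-up
Reagents that add atoms: none
Why: Chelation-controlled Lewis-acid debenzylation, in which magnesium bridges the lactone carbonyl and the peri 8-benzyloxy oxygen so that bromide removes only that benzyl group.

Step 9
Reactants: 11 (3S,4R)-4,6-bis(benzyloxy)-8-hydroxy-7-methoxy-3-methyl-3,4-dihydro-1H-isochromen-1-one
Product: 12 (3S,4R)-4,6-bis(benzyloxy)-7-methoxy-3-methyl-3,4-dihydro-1H-isochromene-1,5,8-trione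
Conditions: (KSO3)2NO (Fremy's salt, 2.5 equiv), KH2PO4 buffer, acetone/H2O, 20 °C
Reagents that add atoms: dipotassium nitrosodisulfonate ([O]N(S(=O)(=O)[O-])S(=O)(=O)[O-].[K+].[K+])
Why: Teuber oxidation converts a phenol with a free para position (C-5, the only unsubstituted ring carbon) into the para-quinone, the chemical counterpart of the presumed enzymatic para-hydroxylation that turns ring A into ring B.

Step 10
Reactants: 12 (3S,4R)-4,6-bis(benzyloxy)-7-methoxy-3-methyl-3,4-dihydro-1H-isochromene-1,5,8-trione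
Product: 14 (3S,4R)-4,5,6,8-tetrakis(benzyloxy)-7-methoxy-3-methyl-3,4-dihydro-1H-isochromen-1-one, via hydroquinone 13 (not isolated)
Conditions: Na2S2O4, EtOAc/H2O, rt; then BnBr (2.5 equiv), K2CO3, Bu4NI (cat.), DMF, 40 °C, Ar
Reagents that add atoms: benzyl bromide (BrCc1ccccc1)
Why: Dithionite reduction of the quinone followed directly by Williamson benzylation under argon gives the protected ring B lactone without handling the air-sensitive hydroquinone.

Step 11
Reactants: 14 (3S,4R)-4,5,6,8-tetrakis(benzyloxy)-7-methoxy-3-methyl-3,4-dihydro-1H-isochromen-1-one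
Product: 17 tert-butyldimethylsilyl 2-[(1R,2S)-1-(benzyloxy)-2-(methanesulfonyloxy)propyl]-3,4,6-tris(benzyloxy)-5-methoxybenzoate, via potassium hydroxy carboxylate 15 (not isolated), via hydroxy silyl ester 16 (not isolated)
Conditions: KOH (1.0 equiv), THF/MeOH/H2O, 40 °C, evaporate and dry; TBSCl (1.05 equiv), DMF/CH2Cl2, 0 °C; then Et3N, MsCl, −20 °C; cold NaHCO3 work-up, used crude
Reagents that add atoms: potassium hydroxide ([K+].[OH-]); tert-butyldimethylsilyl chloride (CC(C)(C)[Si](C)(C)Cl); methanesulfonyl chloride (CS(Cl)(=O)=O)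
Why: Saponification gives the hydroxy carboxylate, TBSCl without imidazole silylates only the carboxylate (which stops relactonisation), and the hindered secondary alcohol is then sulfonylated via sulfene (MsCl/Et3N) with retention at C-2'.

Step 12
Reactants: 17 tert-butyldimethylsilyl 2-[(1R,2S)-1-(benzyloxy)-2-(methanesulfonyloxy)propyl]-3,4,6-tris(benzyloxy)-5-methoxybenzoate; 10 (3S,4R)-4,6,8-tris(benzyloxy)-7-methoxy-3-methyl-3,4-dihydro-1H-isochromen-1-one
Product: 22 hepta-O-benzyl macrodiolide (the target with all five phenols plus both 1'-hydroxyls as benzyl ethers), via acyl chloride mesylate 18 (not isolated), via ring A potassium hydroxy carboxylate 19 (not isolated), via dipotassium alkoxide carboxylate 20 (not isolated), via open-chain carboxylate mesylate 21 (not isolated)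
Conditions: (a) 17, (COCl)2, DMF (cat.), CH2Cl2, 0 °C, then high vacuum; (b) 10, KOH (1.0 equiv), THF/H2O, dry, then KN(SiMe3)2 (1.0 equiv), THF, −78 °C; (c) 20 added to 18, THF, −78 → −40 °C; (d) cannula filtration from KCl into DMF (0.002 M), 18-crown-6, 60 °C
Reagents that add atoms: potassium hydroxide ([K+].[OH-])
Why: Proposed new method: a one-flask head-to-tail heterodimerisation of the bis-nucleophile 20 (alkoxide plus carboxylate from the ring A lactone) with the bis-electrophile 18 (acyl chloride plus 2'-mesylate from the ring B lactone), in which at −78 °C only the hard alkoxide reacts and only at the acyl chloride (O-acylation with retention at C-2' of unit A), leaving the non-basic carboxylate 21 that on dilution and warming displaces the mesylate intramolecularly by SN2 with inversion, so the 12-membered ring closes and the (2'R) centre of unit B is made from the same (2'S) monomer; the closest known reaction types are alkoxide acylation by hindered aroyl chlorides generated from silyl esters with oxalyl chloride/DMF under neutral conditions and the Kruizinga–Kellogg carboxylate-alkylation macrolactonisation, and the sequence copies the presumed head-to-tail joining of two mellein-type units.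

Step 13
Reactants: 22 hepta-O-benzyl macrodiolide
Product: 23 CNP0086623.4
Conditions: H2 (1 atm), 10% Pd/C, EtOAc/MeOH, rt; filtration and evaporation under Ar
Reagents that add atoms: none
Why: Catalytic hydrogenolysis cleaves the seven unhindered PhCH2–O bonds much faster than the hindered secondary ArCH(R)–O bonds ortho to an ester, and neutral conditions avoid translactonisation of the freed 1'-hydroxyls to phthalides and oxidation of the ring B hydroquinone.

**Compound list**
1 | 3,4,5-trihydroxybenzaldehyde | O=Cc1cc(O)c(O)c(O)c1 | starting material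
2 | 3,5-dihydroxy-4-methoxybenzaldehyde | COc1c(O)cc(C=O)cc1O | intermediate
3 | 3,5-bis(benzyloxy)-4-methoxybenzaldehyde | COc1c(OCc2ccccc2)cc(C=O)cc1OCc1ccccc1 | intermediate
4 | 1,3-bis(benzyloxy)-2-methoxy-5-[(1E)-prop-1-en-1-yl]benzene | C/C=C/c1cc(OCc2ccccc2)c(OC)c(OCc2ccccc2)c1 | intermediate
5 | (2S,3S)-2-[3,5-bis(benzyloxy)-4-methoxyphenyl]-3-methyloxirane | C[C@@H]1O[C@H]1c1cc(OCc2ccccc2)c(OC)c(OCc2ccccc2)c1 | intermediate
6 | (1R,2S)-1-(benzyloxy)-1-[3,5-bis(benzyloxy)-4-methoxyphenyl]propan-2-ol | C[C@H](O)[C@H](OCc1ccccc1)c1cc(OCc2ccccc2)c(OC)c(OCc2ccccc2)c1 | intermediate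
7 | (1R,2S)-1-(benzyloxy)-1-[3,5-bis(benzyloxy)-2-bromo-4-methoxyphenyl]propan-2-ol | C[C@H](O)[C@H](OCc1ccccc1)c1cc(OCc2ccccc2)c(OC)c(OCc2ccccc2)c1Br | intermediate
8 | lithium (1R,2S)-1-(benzyloxy)-1-[3,5-bis(benzyloxy)-2-lithio-4-methoxyphenyl]propan-2-olate | C[C@H](O[Li])[C@H](OCc1ccccc1)c1cc(OCc2ccccc2)c(OC)c(OCc2ccccc2)c1[Li] | intermediate
9 | 2-[(1R,2S)-1-(benzyloxy)-2-hydroxypropyl]-4,6-bis(benzyloxy)-5-methoxybenzoic acid | C[C@H](O)[C@H](OCc1ccccc1)c1cc(OCc2ccccc2)c(OC)c(OCc2ccccc2)c1C(=O)O | intermediate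
10 | (3S,4R)-4,6,8-tris(benzyloxy)-7-methoxy-3-methyl-3,4-dihydro-1H-isochromen-1-one | C[C@@H]1OC(=O)c2c(OCc3ccccc3)c(OC)c(OCc3ccccc3)cc2[C@H]1OCc1ccccc1 | intermediate
11 | (3S,4R)-4,6-bis(benzyloxy)-8-hydroxy-7-methoxy-3-methyl-3,4-dihydro-1H-isochromen-1-one | C[C@@H]1OC(=O)c2c(O)c(OC)c(OCc3ccccc3)cc2[C@H]1OCc1ccccc1 | intermediate
12 | (3S,4R)-4,6-bis(benzyloxy)-7-methoxy-3-methyl-3,4-dihydro-1H-isochromene-1,5,8-trione | C[C@@H]1OC(=O)C2=C([C@H]1OCc1ccccc1)C(=O)C(OCc1ccccc1)=C(OC)C2=O | intermediate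
13 | (3S,4R)-4,6-bis(benzyloxy)-5,8-dihydroxy-7-methoxy-3-methyl-3,4-dihydro-1H-isochromen-1-one | C[C@@H]1OC(=O)c2c(O)c(OC)c(OCc3ccccc3)c(O)c2[C@H]1OCc1ccccc1 | intermediate
14 | (3S,4R)-4,5,6,8-tetrakis(benzyloxy)-7-methoxy-3-methyl-3,4-dihydro-1H-isochromen-1-one | C[C@@H]1OC(=O)c2c(OCc3ccccc3)c(OC)c(OCc3ccccc3)c(OCc3ccccc3)c2[C@H]1OCc1ccccc1 | intermediate
15 | potassium 2-[(1R,2S)-1-(benzyloxy)-2-hydroxypropyl]-3,4,6-tris(benzyloxy)-5-methoxybenzoate | C[C@H](O)[C@H](OCc1ccccc1)c1c(OCc2ccccc2)c(OCc2ccccc2)c(OC)c(OCc2ccccc2)c1C(=O)[O-].[K+] | intermediate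
16 | tert-butyldimethylsilyl 2-[(1R,2S)-1-(benzyloxy)-2-hydroxypropyl]-3,4,6-tris(benzyloxy)-5-methoxybenzoate | C[C@H](O)[C@H](OCc1ccccc1)c1c(OCc2ccccc2)c(OCc2ccccc2)c(OC)c(OCc2ccccc2)c1C(=O)O[Si](C)(C)C(C)(C)C | intermediate
17 | tert-butyldimethylsilyl 2-[(1R,2S)-1-(benzyloxy)-2-(methanesulfonyloxy)propyl]-3,4,6-tris(benzyloxy)-5-methoxybenzoate | C[C@H](OS(C)(=O)=O)[C@H](OCc1ccccc1)c1c(OCc2ccccc2)c(OCc2ccccc2)c(OC)c(OCc2ccccc2)c1C(=O)O[Si](C)(C)C(C)(C)C | intermediate
18 | 2-[(1R,2S)-1-(benzyloxy)-2-(methanesulfonyloxy)propyl]-3,4,6-tris(benzyloxy)-5-methoxybenzoyl chloride | C[C@H](OS(C)(=O)=O)[C@H](OCc1ccccc1)c1c(OCc2ccccc2)c(OCc2ccccc2)c(OC)c(OCc2ccccc2)c1C(Cl)=O | intermediate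
19 | potassium 2-[(1R,2S)-1-(benzyloxy)-2-hydroxypropyl]-4,6-bis(benzyloxy)-5-methoxybenzoate | C[C@H](O)[C@H](OCc1ccccc1)c1cc(OCc2ccccc2)c(OC)c(OCc2ccccc2)c1C(=O)[O-].[K+] | intermediate
20 | dipotassium 2-[(1R,2S)-1-(benzyloxy)-2-oxidopropyl]-4,6-bis(benzyloxy)-5-methoxybenzoate | C[C@H]([O-])[C@H](OCc1ccccc1)c1cc(OCc2ccccc2)c(OC)c(OCc2ccccc2)c1C(=O)[O-].[K+].[K+] | intermediate
21 | potassium 2-[(1R,2S)-1-(benzyloxy)-2-({2-[(1R,2S)-1-(benzyloxy)-2-(methanesulfonyloxy)propyl]-3,4,6-tris(benzyloxy)-5-methoxybenzoyl}oxy)propyl]-4,6-bis(benzyloxy)-5-methoxybenzoate | C[C@H](OC(=O)c1c(OCc2ccccc2)c(OC)c(OCc2ccccc2)c(OCc2ccccc2)c1[C@@H](OCc1ccccc1)[C@H](C)OS(C)(=O)=O)[C@H](OCc1ccccc1)c1cc(OCc2ccccc2)c(OC)c(OCc2ccccc2)c1C(=O)[O-].[K+] | intermediate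
22 | hepta-O-benzyl macrodiolide: 12-membered head-to-tail dilactone in which the ring A acyl (4,6-bis(benzyloxy)-5-methoxybenzoyl) esterifies O-2' of the (1'R,2'R) side chain on ring B and the ring B acyl (3,4,6-tris(benzyloxy)-5-methoxybenzoyl) esterifies O-2' of the (1'R,2'S) side chain on ring A, both 1'-oxygens benzylated | COc1c(OCc3ccccc3)cc2c(c1OCc1ccccc1)C(=O)O[C@H](C)[C@H](OCc1ccccc1)c1c(OCc3ccccc3)c(OCc3ccccc3)c(OC)c(OCc3ccccc3)c1C(=O)O[C@@H](C)[C@@H]2OCc1ccccc1 | intermediate
23 | CNP0086623.4: the same 12-membered diolide with five free phenols and two free (1'R) benzylic hydroxyls; unit B side chain (1'R,2'R), unit A side chain (1'R,2'S) | COc1c(O)cc2c(c1O)C(=O)O[C@H](C)[C@H](O)c1c(O)c(O)c(OC)c(O)c1C(=O)O[C@@H](C)[C@@H]2O | target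

**Step count**
Total steps: 13. Longest linear sequence: 13 (steps 1–7 to lactone 10, steps 8–11 to 17, then steps 12 and 13; lactone 10 re-enters in step 12).

**Three steps most likely to fail, with fallbacks**

Step 12 (one-flask acylation and alkylative ring closure). Elimination of the mesylate, chloride scrambling at C-2' or slow acylation of the hindered alkoxide could spoil it. The fallback makes the two ester bonds in separate operations and closes the ring by a Mitsunobu reaction. It sets out from 14: the potassium salt 15 is silylated twice (TBSCl, imidazole, DMF) to tert-butyldimethylsilyl 2-[(1R,2S)-1-(benzyloxy)-2-(tert-butyldimethylsilyloxy)propyl]-3,4,6-tris(benzyloxy)-5-methoxybenzoate F1. Oxalyl chloride/DMF converts this into 2-[(1R,2S)-1-(benzyloxy)-2-(tert-butyldimethylsilyloxy)propyl]-3,4,6-tris(benzyloxy)-5-methoxybenzoyl chloride F2, which acylates dianion 20 (made from 10 as in step 12) to the silyl-protected ester acid F3. HF·pyridine in THF removes the silyl ether to give the seco hydroxy acid F4. PPh3/DIAD in toluene at high dilution then closes the ring with inversion at C-2' of unit B, and the route is rejoined at 22.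

Step 9 (Teuber oxidation of a hydrogen-bonded, carbonyl-deactivated phenol). If the quinone does not form cleanly, the C-5 oxygen is brought in by halogenation and C–O cross-coupling instead of oxidation. The fallback sets out from 11: NBS in MeCN brominates the only free ring position to give (3S,4R)-4,6-bis(benzyloxy)-5-bromo-8-hydroxy-7-methoxy-3-methyl-3,4-dihydro-1H-isochromen-1-one F5. BnBr/K2CO3 gives (3S,4R)-4,6,8-tris(benzyloxy)-5-bromo-7-methoxy-3-methyl-3,4-dihydro-1H-isochromen-1-one F6. Etherification with benzyl alcohol (Pd2(dba)3, RockPhos, Cs2CO3, toluene, 90 °C) then gives 14 directly, so steps 9 and 10 are bypassed and the route is rejoined at 14.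

Step 13 (global hydrogenolysis). The risks are partial loss of the benzylic C-1' oxygens, phthalide-type translactonisation and oxidation of the ring B hydroquinone. The fallback sets out from 22 and replaces reduction by Lewis-acid dealkylation with a cation scavenger (BCl3, pentamethylbenzene, CH2Cl2, −78 °C, quench with MeOH/CHCl3 at −78 °C). It arrives directly at 23 and makes no new compound.

**Further compounds**
F1 | step 12 | tert-butyldimethylsilyl 2-[(1R,2S)-1-(benzyloxy)-2-(tert-butyldimethylsilyloxy)propyl]-3,4,6-tris(benzyloxy)-5-methoxybenzoate | C[C@H](O[Si](C)(C)C(C)(C)C)[C@H](OCc1ccccc1)c1c(OCc2ccccc2)c(OCc2ccccc2)c(OC)c(OCc2ccccc2)c1C(=O)O[Si](C)(C)C(C)(C)C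
F2 | step 12 | 2-[(1R,2S)-1-(benzyloxy)-2-(tert-butyldimethylsilyloxy)propyl]-3,4,6-tris(benzyloxy)-5-methoxybenzoyl chloride | C[C@H](O[Si](C)(C)C(C)(C)C)[C@H](OCc1ccccc1)c1c(OCc2ccccc2)c(OCc2ccccc2)c(OC)c(OCc2ccccc2)c1C(Cl)=O
F3 | step 12 | 2-[(1R,2S)-1-(benzyloxy)-2-({2-[(1R,2S)-1-(benzyloxy)-2-(tert-butyldimethylsilyloxy)propyl]-3,4,6-tris(benzyloxy)-5-methoxybenzoyl}oxy)propyl]-4,6-bis(benzyloxy)-5-methoxybenzoic acid | C[C@H](OC(=O)c1c(OCc2ccccc2)c(OC)c(OCc2ccccc2)c(OCc2ccccc2)c1[C@@H](OCc1ccccc1)[C@H](C)O[Si](C)(C)C(C)(C)C)[C@H](OCc1ccccc1)c1cc(OCc2ccccc2)c(OC)c(OCc2ccccc2)c1C(=O)O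
F4 | step 12 | 2-[(1R,2S)-1-(benzyloxy)-2-({2-[(1R,2S)-1-(benzyloxy)-2-hydroxypropyl]-3,4,6-tris(benzyloxy)-5-methoxybenzoyl}oxy)propyl]-4,6-bis(benzyloxy)-5-methoxybenzoic acid | C[C@H](OC(=O)c1c(OCc2ccccc2)c(OC)c(OCc2ccccc2)c(OCc2ccccc2)c1[C@@H](OCc1ccccc1)[C@H](C)O)[C@H](OCc1ccccc1)c1cc(OCc2ccccc2)c(OC)c(OCc2ccccc2)c1C(=O)O
F5 | step 9 | (3S,4R)-4,6-bis(benzyloxy)-5-bromo-8-hydroxy-7-methoxy-3-methyl-3,4-dihydro-1H-isochromen-1-one | C[C@@H]1OC(=O)c2c(O)c(OC)c(OCc3ccccc3)c(Br)c2[C@H]1OCc1ccccc1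
F6 | step 9 | (3S,4R)-4,6,8-tris(benzyloxy)-5-bromo-7-methoxy-3-methyl-3,4-dihydro-1H-isochromen-1-one | C[C@@H]1OC(=O)c2c(OCc3ccccc3)c(OC)c(OCc3ccccc3)c(Br)c2[C@H]1OCc1ccccc1
F0 | step 13 | none | none
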